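I could not ask a molecule of product when it was made, and that date was what I needed.

    left-handed substrate ⇌ right-handed substrate (k1 = 0.050 /s, Ea1 = 107 kJ/mol)
    partner + free catalyst → spent catalyst (k2 = 0.41 /M/s, Ea2 = 74.0 kJ/mol)
    partner + free catalyst + left-handed substrate → free catalyst + left-handed product (k3 = 550 /M²/s, Ea3 = 48.0 kJ/mol)
    partner + free catalyst + right-handed substrate → free catalyst + right-handed product (k4 = 35 /M²/s, Ea4 = 43.0 kJ/mol)
    solid reagent ⇌ partner, rate k5*(cs5 - [partner]) while solid is left; crystals form when [partner] > cs5 (cs5 = 11 mM, k5 = 0.087 /s)
    left-handed product ⇌ right-handed product (k6 = 0.0016 /s, Ea6 = 102 kJ/mol)
    (constants at 100 °C)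

| flask | left-handed substrate | solid reagent | free catalyst | right-handed substrate | temperature | time |
|---|---|---|---|---|---|---|
| theta | 0.10 M | 0.400 M | 0.56 mM | 0.10 M | 100 °C | 8.0 min |
| beta | 0.10 M | 0.400 M | 0.56 mM | 0.10 M | 85 °C | 8.0 min |
| gamma | 0.10 M | 0.400 M | 0.56 mM | 0.10 M | 115 °C | 8.0 min |

- free catalyst is single-handed; left-handed substrate and right-handed substrate are mirror images of each other, charged as a racemate, each of them at the stated concentration
- given per volume of solution although it is solid: solid reagent
- constants are those at 100 °C; use the activation energies for any other temperature
- at the start none of the solid reagent is in solution
- an excess is the difference of the two amounts in percent of their sum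
- an excess is below zero if the other one leads

- the flask that comes out highest in excess of left-handed product over right-handed product, or "all alike" when all lie within 1.5 percentage points (theta / beta / gamma / all alike)
- excess of left-handed product over right-handed product at the end, theta
- excess of left-handed product over right-handed product at the end, beta
- excess of left-handed product over right-handed product at the end, gamma

I began with the bench rule. In theta, with partner at its solubility and free catalyst at its charge, the two substrate forms turn into each other faster than the catalyst draws them off: they relax at 6.00 /min against 0.203 /min for the left-handed one. So I followed one molecule. At its first fork it picks a hand, with odds equal to the selectivity factor, 15.7 in theta. The rule then gives an excess s, the difference of the two catalysed constants over their sum: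

s: theta 0.880, beta 0.873, gamma 0.887

Gamma and beta differ there by 1.4 percentage points, so the rule told me little. But the molecule meets a second fork. Product turns into its mirror image, and an excess decays at a, 2 times the rate constant of that turning. I put the border of the rule where a × time nears 1:

a: theta 0.192 /min, beta 0.0485 /min, gamma 0.684 /min
a × time: beta 0.388, theta 1.54, gamma 5.47

Beta lay inside that border, while theta and gamma lay beyond it. Births are also uneven. Dissolving relaxes with a half-life of 0.133 min, short against the time, so I held partner at its solubility. In my reckoning free catalyst then dies at d, its loss constant times that solubility. Taking substrate as steady, I let births thin out at d: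

d: theta 0.271 /min, beta 0.0997 /min, gamma 0.680 /min
d/(a − d) × (e^(−dt) − e^(−at)) / (1 − e^(−dt)): theta 0.391, beta 0.808, gamma 0.0233

This is the kept share: e^(−a × age at the end), averaged over the product molecules by birth. Multiplied by s, it gave what I committed to:

theta 34.4 %, beta 70.5 %, gamma 2.07 %; highest beta

The forecast named beta, with 36 % for theta, 70 % for beta and 3.2 % for gamma, holding that the “final excess is therefore set by how much product racemises before the end”. My figures stood a little below it for theta and gamma.

The simulation gave beta as highest, with 36.0 % for theta, 70.2 % for beta and 3.02 % for gamma.

With the turning between the product forms struck out, gamma ended at 88.7 % instead of 3.02 %, so that turning is the main reason for its low excess. Read back from the flask, gamma's kept share was 0.0340, against my 0.0233.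

A neighbour like gamma but with 0.0022 M of free catalyst has the same a and d in my reckoning, so my kept share for it was again 0.0233 and I expected 2.07 %. It gave 4.27 %, although left-handed product stood at 34.7 % of the charge against 12.8 % in gamma.

(The numbers are invented; the flask was simulated.)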